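**Assumptions**
- "Isobutylshikonin" is read as the (R)-configured isobutyrate (2-methylpropanoate) of shikonin, exactly as the SMILES shows (side-chain C1′ = R).
- In Step 7 the (R,R)-ligand is assumed to give the (R)-ester, by analogy with α-aryl enamide and enol-ester reductions. If the first analytical run shows (S), the (S,S)-ligand is used with nothing else changed.

**Retrosynthetic overview**
1. Target 14 ⇐ naphthazarin diacetate 13 (cleave two aryl acetates) ⇐ tetramethyl ether 10 by an oxidation-state relay (CAN; Zn/Ac2O; CAN) that leaves the side chain alone.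
2. 10 ⇐ dienyl isobutyrate 9 by enantioselective 1,2-hydrogenation (proposed new step); this sets C1′ (R) with the isobutyrate already in place.
3. 9 ⇐ ketone 7 by O-acylation of its dienolate with isobutyric anhydride 8; 7 ⇐ aryllithium from bromide 4 + Weinreb amide 6 (forms the C2–C1′ bond).
4. 4 ⇐ 1,5-dimethoxynaphthalene 1 (dibromination, Cu-methoxylation, monobromination).
5. Ring order: no ring is built. Both naphthalene rings come intact from 1; only substitution and oxidation level change.

**Route**

Step 1
Reactants: 1, 1,5-dimethoxynaphthalene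
Product: 2, 4,8-dibromo-1,5-dimethoxynaphthalene
Conditions: NBS (2.1 equiv), MeCN, rt, dark
Reagents that add atoms: N-bromosuccinimide, O=C1CCC(=O)N1Br
Why: Electrophilic aromatic bromination occurs para to each methoxy group (C4 and C8), the most activated positions.

Step 2
Reactants: 2, 4,8-dibromo-1,5-dimethoxynaphthalene
Product: 3, 1,4,5,8-tetramethoxynaphthalene
Conditions: NaOMe (excess), CuI, MeOH/DMF, reflux
Reagents that add atoms: sodium methoxide, [Na+].[O-]C
Why: Copper-mediated Ullmann-type methoxylation replaces both aryl bromides.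

Step 3
Reactants: 3, 1,4,5,8-tetramethoxynaphthalene
Product: 4, 2-bromo-1,4,5,8-tetramethoxynaphthalene
Conditions: NBS (1.0 equiv), CH2Cl2, 0 °C → rt
Reagents that add atoms: N-bromosuccinimide, O=C1CCC(=O)N1Br
Why: All four free positions are equivalent, so one equivalent of NBS gives a single monobromide by electrophilic bromination, and the bromine slows a second substitution.

Step 4
Reactants: 5, 4-methylpent-3-enoic acid
Product: 6, N-methoxy-N,4-dimethylpent-3-enamide (Weinreb amide)
Conditions: CDI, CH2Cl2, rt; then MeNH(OMe)·HCl, rt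
Reagents that add atoms: N,O-dimethylhydroxylamine hydrochloride, CNOC.Cl
Why: Acyl-imidazolide amidation (Weinreb amide formation) is near-neutral, so the β,γ-alkene does not move into conjugation.

Step 5
Reactants: 4, 2-bromo-1,4,5,8-tetramethoxynaphthalene; 6, N-methoxy-N,4-dimethylpent-3-enamide
Product: 7, 4-methyl-1-(1,4,5,8-tetramethoxynaphthalen-2-yl)pent-3-en-1-one
Conditions: n-BuLi (1.05 equiv), THF, −78 °C, 15 min; then 6, −78 → −20 °C; aq. NH4Cl
Reagents that add atoms: none beyond reactant 6 (CC(C)=CCC(=O)N(C)OC), which supplies the acyl group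
Why: Br–Li exchange gives the ortho-methoxy-stabilised aryllithium, and Weinreb ketone synthesis stops at the ketone because the chelated tetrahedral intermediate survives until quench.

Step 6
Reactants: 7, 4-methyl-1-(1,4,5,8-tetramethoxynaphthalen-2-yl)pent-3-en-1-one; 8, isobutyric anhydride
Product: 9, (1Z)-4-methyl-1-(1,4,5,8-tetramethoxynaphthalen-2-yl)penta-1,3-dien-1-yl 2-methylpropanoate
Conditions: KHMDS (1.1 equiv), THF, −78 °C; then (i-PrCO)2O (1.3 equiv), −78 → 0 °C; Et3N-deactivated silica
Reagents that add atoms: isobutyric anhydride (8), CC(C)C(=O)OC(=O)C(C)C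
Why: The doubly activated α-CH2 is deprotonated to the Z(O)-dienolate (bulky aryl cis to H), and this potassium enolate is O-acylated by the anhydride (enol ester formation) to give the (1Z)-dienyl ester.

Step 7
Reactants: 9, (1Z)-dienyl isobutyrate
Product: 10, (1R)-4-methyl-1-(1,4,5,8-tetramethoxynaphthalen-2-yl)pent-3-en-1-yl 2-methylpropanoate
Conditions: [Rh(cod)((R,R)-Et-DuPhos)]BF4 (2 mol %), H2 (5 bar), degassed THF/MeOH, 25 °C
Reagents that add atoms: none (H2 only)
Why: Proposed new method: enantioselective, strictly 1,2-selective Rh(I)–bisphosphine hydrogenation of a 1-aryl-1-acyloxy-1,3-diene. The isobutyrate C=O and the C1=C2 bond chelate cationic Rh, hydride goes to C2, and Rh sits on C1 as a five-membered α-acyloxyalkyl chelate that is not allylic, so no π-allyl and no 1,4-reduction is expected. C–H reductive elimination then sets C1 as (R) on the face chosen by the C2-symmetric ligand. The gem-dimethyl terminus clashes with the C1 acyloxy group in the s-cis form, which disfavours η4-diene binding, and the non-chelating trisubstituted alkene is inert to this catalyst. Closest known reaction type: Rh–DuPhos asymmetric hydrogenation of 1-arylvinyl esters and of 2-acyloxy-1,3-dienes and dienamides, where only the chelating C=C is reduced.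

Step 8
Reactants: 10, (R)-tetramethyl ether isobutyrate
Product: 11, (1R)-1-(1,4-dimethoxy-5,8-dioxo-5,8-dihydronaphthalen-2-yl)-4-methylpent-3-en-1-yl 2-methylpropanoate (the 6-substituted 5,8-dimethoxy-1,4-naphthoquinone)
Conditions: CAN (2.6 equiv), MeCN/H2O, 0 °C, 15 min; chromatography
Reagents that add atoms: water, O
Why: CAN oxidative demethylation takes place mainly on the unsubstituted ring, because the acyloxyalkyl group makes its own ring less electron-rich; the minor regioisomer is removed by chromatography and the stereocentre is untouched.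

Step 9
Reactants: 11, dimethoxy-quinone
Product: 12, (1R)-1-[5,8-bis(acetyloxy)-1,4-dimethoxynaphthalen-2-yl]-4-methylpent-3-en-1-yl 2-methylpropanoate
Conditions: Zn dust, Ac2O, Et3N, DMAP (cat.), CH2Cl2, 0 °C → rt
Reagents that add atoms: acetic anhydride, CC(=O)OC(C)=O
Why: Reductive acetylation traps the hydroquinone as an electron-poor diacetate, and this hydroquinone is on the ring that does not carry the benzylic ester, so no quinone-methide elimination can occur.

Step 10
Reactants: 12, diacetoxy-dimethoxynaphthalene
Product: 13, (1R)-1-[5,8-bis(acetyloxy)-1,4-dioxo-1,4-dihydronaphthalen-2-yl]-4-methylpent-3-en-1-yl 2-methylpropanoate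
Conditions: CAN (2.6 equiv), MeCN/H2O, 0 °C, 15 min
Reagents that add atoms: water, O
Why: With the other ring deactivated as the diacetate, CAN oxidative demethylation can only occur on the dimethoxy ring, giving the quinone that carries the side chain.

Step 11
Reactants: 13, naphthazarin diacetate
Product: 14, isobutylshikonin, (1R)-1-(5,8-dihydroxy-1,4-dioxo-1,4-dihydronaphthalen-2-yl)-4-methylpent-3-en-1-yl 2-methylpropanoate
Conditions: K2CO3 (2.2 equiv), MeOH/THF, 0 °C, 15 min; then pH 4 buffer
Reagents that add atoms: none
Why: Chemoselective methanolysis removes the two aryl acetates (acidic, quinone-conjugated phenoxide leaving groups) far faster than the hindered secondary alkyl isobutyrate, and the naphthazarin dianion formed protects C1′–H from deprotonation, so (R) is kept.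

**Compound list**
1 | 1,5-dimethoxynaphthalene | COc1cccc2c(OC)cccc12 | starting material
2 | 4,8-dibromo-1,5-dimethoxynaphthalene | COc1ccc(Br)c2c(OC)ccc(Br)c12 | intermediate
3 | 1,4,5,8-tetramethoxynaphthalene | COc1ccc(OC)c2c(OC)ccc(OC)c12 | intermediate
4 | 2-bromo-1,4,5,8-tetramethoxynaphthalene | COc1cc(Br)c(OC)c2c(OC)ccc(OC)c12 | intermediate
5 | 4-methylpent-3-enoic acid | CC(C)=CCC(=O)O | starting material
6 | N-methoxy-N,4-dimethylpent-3-enamide | CC(C)=CCC(=O)N(C)OC | intermediate
7 | 4-methyl-1-(1,4,5,8-tetramethoxynaphthalen-2-yl)pent-3-en-1-one | CC(C)=CCC(=O)c1cc(OC)c2c(OC)ccc(OC)c2c1OC | intermediate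
8 | isobutyric anhydride (2-methylpropanoic anhydride) | CC(C)C(=O)OC(=O)C(C)C | starting material
9 | (1Z)-4-methyl-1-(1,4,5,8-tetramethoxynaphthalen-2-yl)penta-1,3-dien-1-yl 2-methylpropanoate | CC(C)=C/C=C(\OC(=O)C(C)C)c1cc(OC)c2c(OC)ccc(OC)c2c1OC | intermediate
10 | (1R)-4-methyl-1-(1,4,5,8-tetramethoxynaphthalen-2-yl)pent-3-en-1-yl 2-methylpropanoate | CC(C)=CC[C@@H](OC(=O)C(C)C)c1cc(OC)c2c(OC)ccc(OC)c2c1OC | intermediate
11 | (1R)-1-(1,4-dimethoxy-5,8-dioxo-5,8-dihydronaphthalen-2-yl)-4-methylpent-3-en-1-yl 2-methylpropanoate | CC(C)=CC[C@@H](OC(=O)C(C)C)c1cc(OC)c2C(=O)C=CC(=O)c2c1OC | intermediate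
12 | (1R)-1-[5,8-bis(acetyloxy)-1,4-dimethoxynaphthalen-2-yl]-4-methylpent-3-en-1-yl 2-methylpropanoate | CC(C)=CC[C@@H](OC(=O)C(C)C)c1cc(OC)c2c(OC(C)=O)ccc(OC(C)=O)c2c1OC | intermediate
13 | (1R)-1-[5,8-bis(acetyloxy)-1,4-dioxo-1,4-dihydronaphthalen-2-yl]-4-methylpent-3-en-1-yl 2-methylpropanoate | CC(C)=CC[C@@H](OC(=O)C(C)C)C1=CC(=O)c2c(OC(C)=O)ccc(OC(C)=O)c2C1=O | intermediate
14 | Isobutylshikonin, (1R)-1-(5,8-dihydroxy-1,4-dioxo-1,4-dihydronaphthalen-2-yl)-4-methylpent-3-en-1-yl 2-methylpropanoate | CC(C)=CC[C@@H](OC(=O)C(C)C)C1=CC(=O)c2c(O)ccc(O)c2C1=O | target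

**Totals**
Total steps: 11. Longest linear sequence: 10 (Steps 1–3 and 5–11, from 1); Step 4 is a one-step branch.

**Three steps most likely to fail**
1. Step 7 (proposed new hydrogenation). Risks are low ee from the twisted ortho-methoxy naphthyl group, competing 1,4-reduction or alkene migration, and slow turnover. Fallback (known chemistry): reduce ketone 7 with (+)-DIP-Cl (THF, −25 °C), the reagent-controlled asymmetric reduction of aryl ketones, to the (R)-carbinol, then acylate with isobutyric anhydride/DMAP/Et3N to reach 10 without going through 9.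
2. Step 11 (selective removal of two aryl acetates beside the side-chain ester on a base-sensitive quinone). Fallback: saponify all three esters (1 M NaOH, rt, then acidify) to (R)-shikonin, then esterify only the side-chain alcohol with isobutyric acid/DCC/DMAP (CH2Cl2, 0 °C); the peri-phenols are intramolecularly hydrogen-bonded and do not react.
3. Step 8 (first CAN oxidation). Risks are incomplete regioselectivity and acid-promoted loss of the electron-rich benzylic ester. Fallback: change the protecting-group strategy and build Steps 3–7 on the peri-bridged bis(methylene acetal) core, 1,8:4,5-bis(methylenedioxy)naphthalene, which is released to the naphthazarin in a single anodic oxidation, replacing Steps 8–11.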